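The ten-membered carbocycle (ring A) is disconnected at C3–C4. The key step exploits the exocyclic methylene C15 on C4, with C3 bonded to C4 and the ester-bearing C1=C10 alkene two carbons further round ring A, which is the imprint of a branched alkyne–alkene Alder-ene coupling. One ruthenium-catalysed operation closes ring A, creates C4=C15 and leaves a C1=C2 alkene that base then moves into conjugation with the C14 ester. The precursor is an enyne built on the preformed trans-disubstituted α-methylene lactone (ring B): C6 carries the silyl-protected propargylic alcohol (C5, C4≡C15) and C7 carries the C8 angelate chain that ends in a C10 ester bearing an allyl group (C1–C3).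

Key step: step 14

Remark: atoms are labelled C1–C15 as in the target (C12 lactone carbonyl, C13 lactone methylene, C14 ester carbon, C15 methylene on C4); C11 in 9–24 and C10 in 23–26 are not controlled and are carried as epimer mixtures, because both carbons end up sp2.

Step 1
Reactants: 1 (+)-2,3-O-isopropylidene-L-threitol
Product: 2 mono-TBS ether of 1
Conditions: NaH (1 equiv), THF, 0 °C to rt; TBSCl (1 equiv)
Reagents that add atoms: tert-butyldimethylsilyl chloride, CC(C)(C)[Si](C)(C)Cl
Why: One equivalent of NaH gives the poorly soluble monoalkoxide of the C2-symmetric diol, which is silylated once (standard monosilylation of a symmetric diol); no stereocentre is touched.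

Step 2
Reactants: 2 mono-TBS ether; 3 methyl (triphenylphosphoranylidene)acetate
Product: 5 γ-alkoxy E-enoate, via aldehyde 4 (not isolated)
Conditions: (COCl)2, DMSO, CH2Cl2, −78 °C; Et3N; then 3, −78 °C to rt
Reagents that add atoms: none
Why: Swern oxidation gives the α-alkoxy aldehyde (its trans-dioxolane is the stable isomer, so C6 should not epimerise) and the stabilised ylide converts it in the same flask into the enoate by Wittig olefination, mainly E; a minor Z isomer is expected to lead to the same C7 configuration in step 3.

Step 3
Reactants: 5 γ-alkoxy E-enoate; 6 vinylmagnesium bromide; 7 N,N-dimethylmethyleneiminium iodide (Eschenmoser's salt)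
Product: 9 C7-vinyl β-amino ester, via silyl ketene acetal 8 (not isolated)
Conditions: 6, CuI, TMSCl, THF, −78 °C; then 7, CH2Cl2, −78 °C to rt; aq. NaHCO3
Reagents that add atoms: none
Why: Chlorosilane-accelerated conjugate addition of the vinylcuprate should occur anti to the C6–O bond (Felkin–Anh-type transition state, C–O antiperiplanar to the incoming reagent, hydrogen inside), which sets C7, and the silyl ketene acetal is then aminomethylated by the iminium salt (Mannich reaction), which installs C13 as an amine-masked methylene.

Step 4
Reactants: 9 C7-vinyl β-amino ester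
Product: 10 primary alcohol
Conditions: TBAF, THF, 0 °C to rt
Reagents that add atoms: none
Why: Fluoride cleaves the primary TBS ether (desilylation) and leaves the acetonide, the ester and the amine untouched.

Step 5
Reactants: 10 primary alcohol
Product: 11 C4 aldehyde
Conditions: SO3·pyridine, DMSO, iPr2NEt, CH2Cl2, 0 °C
Reagents that add atoms: none
Why: Parikh–Doering oxidation gives the aldehyde under non-acidic conditions that tolerate the tertiary amine; C5 sits in a trans-dioxolane and should keep its configuration.

Step 6
Reactants: 11 C4 aldehyde; 12 dimethyl (1-diazo-2-oxopropyl)phosphonate (Ohira–Bestmann reagent)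
Product: 13 terminal alkyne
Conditions: 12, K2CO3, MeOH, 0 °C to rt
Reagents that add atoms: none
Why: Ohira–Bestmann homologation (diazoalkene, then 1,2-shift in the alkylidene carbene) converts the aldehyde into the C4≡C15 alkyne under conditions that the methyl ester, the acetonide and the amine survive.

Step 7
Reactants: 13 terminal alkyne
Product: 14 hydroxy lactone
Conditions: TFA/H2O, 0 °C to rt; NaHCO3 work-up
Reagents that add atoms: none
Why: Aqueous acid hydrolyses the acetonide and the freed C6 hydroxyl closes the five-membered lactone on the methyl ester (acid-catalysed lactonisation, preferred over the six-membered ring through O5), which leaves C5–OH free and gives the trans C6/C7 lactone from the anti adduct.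

Step 8
Reactants: 14 hydroxy lactone
Product: 15 TES ether
Conditions: TESCl, imidazole, CH2Cl2, 0 °C
Reagents that add atoms: chlorotriethylsilane, CC[Si](CC)(CC)Cl
Why: Imidazole-promoted O-silylation protects the secondary propargylic alcohol, which would otherwise be acylated in step 11 and could undergo redox isomerisation in step 14.

Step 9
Reactants: 15 TES ether
Product: 16 C8 aldehyde
Conditions: OsO4 (cat.), NaIO4, 2,6-lutidine, dioxane/H2O, rt
Reagents that add atoms: sodium periodate, [Na+].[O-]I(=O)(=O)=O
Why: In this Lemieux–Johnson cleavage OsO4 dihydroxylates only the monosubstituted vinyl group (the alkyne is inert) and periodate cleaves the diol to the aldehyde, which is used crude because a β-acyloxy aldehyde is prone to elimination.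

Step 10
Reactants: 16 C8 aldehyde; 17 methyl 2-(bromomethyl)acrylate
Product: 19 (8R)-homoallylic alcohol, via trimethylsilyl ether 18 (not isolated)
Conditions: 17, CrCl2 (10 mol%), 3,6-diphenyl-1,8-bis(4-isopropyl-4,5-dihydrooxazol-2-yl)carbazole (12 mol%, enantiomer chosen for Re-face delivery), Mn, TMSCl, iPr2NEt, THF, rt; then citric acid, MeOH, 0 °C
Reagents that add atoms: none
Why: In this catalytic asymmetric Nozaki–Hiyama allylation the 2-(methoxycarbonyl)allylchromium species adds through a chair transition state on the chiral chromium complex, which should deliver it to the Re face of C8 and set the 8R centre under catalyst control, the substrate bias being small because both neighbours of C7 are ring carbons.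

Step 11
Reactants: 19 (8R)-homoallylic alcohol; 20 angelic acid
Product: 21 C8 angelate
Conditions: 20, 2,4,6-trichlorobenzoyl chloride, Et3N, toluene, rt; then 19, 70 °C
Reagents that add atoms: none
Why: Yamaguchi-type esterification through the mixed anhydride, run without a nucleophilic pyridine catalyst, acylates hindered secondary alcohols without Z to E isomerisation of the angelate; C8 keeps its configuration.

Step 12
Reactants: 21 C8 angelate; 6 vinylmagnesium bromide
Product: 23 C10 allyl ester, via silyl ketene acetal 22 (not isolated)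
Conditions: 6, CuI, TMSCl, THF, −78 °C; aq. NH4Cl
Reagents that add atoms: none
Why: Chlorosilane-accelerated 1,4-addition of the vinylcuprate goes to the α-substituted acrylate, the only good acceptor present (the angelate is α,β-disubstituted and the lactone methylene is still masked as the amine), and hydrolysis of the silyl ketene acetal gives the ester with an uncontrolled C10 centre.

Step 13
Reactants: 23 C10 allyl ester
Product: 25 enyne bearing the free lactone methylene, via ammonium iodide 24 (not isolated)
Conditions: MeI, MeCN, rt; then sat. aq. NaHCO3, EtOAc, rt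
Reagents that add atoms: none
Why: N-Methylation gives the quaternary ammonium salt, which undergoes E1cB (Hofmann-type) elimination with bicarbonate and unveils the α-methylene lactone, the classical unmasking of an amine-protected methylene lactone; it is done only now because the free methylene would not survive step 12.

Step 14
Reactants: 25 enyne bearing the free lactone methylene
Product: 26 macrocyclic 1,4-diene
Conditions: [CpRu(MeCN)3]PF6 (10–20 mol%), acetone, 50 °C, 0.002 M, slow addition of 25
Reagents that add atoms: none
Why: Proposed new method: the cationic CpRu fragment binds the terminal alkyne and the monosubstituted alkene of 25 and couples them oxidatively to a ruthenacyclopentene in which C3 is bonded to the substituted alkyne carbon C4; β-hydride elimination from C1 and C15–H reductive elimination then release the E-configured 1,4-diene, which is the mechanism of the ruthenium-catalysed alkene–alkyne Alder-ene coupling, established intermolecularly and for closure of large rings but not for a ten-membered carbocycle. Ring A is closed in exo fashion at the alkyne (C4 in the ring, C15 outside), a closure that the trans-disubstituted lactone pre-organises and that high dilution protects from oligomerisation. No stereocentre is formed, and the two C10 epimers give two diastereomers of 26 that converge in step 15. The step needs bond formation at C4 and not at C15, which is the usual preference of terminal alkynes with this catalyst and is reinforced here because the alternative would be an eleven-membered ring holding two E alkenes. It also needs the catalyst to choose the C2=C3 alkene, the only monosubstituted, electron-neutral alkene with allylic hydrogens (on C1) placed for β-hydride elimination; the lactone methylene and the angelate are 1,1-di- and trisubstituted, electron-poor, and offer no such hydrogen.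

Step 15
Reactants: 26 macrocyclic 1,4-diene
Product: 27 conjugated C14 ester
Conditions: DBU, CH2Cl2, rt
Reagents that add atoms: none
Why: DBU removes the C10 proton, which is α to the ester and allylic, and the dienolate is reprotonated at C2 (base-mediated conjugation of a β,γ-unsaturated ester), so both C10 epimers should converge on the thermodynamically preferred enoate with C2 trans to the ester, that is ring-cis in ring A.

Step 16
Reactants: 27 conjugated C14 ester
Product: 28 target CNP0163095.1
Conditions: HF·pyridine, pyridine, THF, 0 °C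
Reagents that add atoms: none
Why: Buffered HF·pyridine cleaves the TES ether (fluoride-mediated desilylation) and spares the lactone, both esters and the alkenes.

Compound list

1 | (4S,5S)-2,2-dimethyl-1,3-dioxolane-4,5-dimethanol, (+)-2,3-O-isopropylidene-L-threitol (commercial acetonide of the diol from L-tartaric acid) | OC[C@@H]1OC(C)(C)O[C@H]1CO | starting material
2 | [(4S,5S)-5-(tert-butyldimethylsilyloxymethyl)-2,2-dimethyl-1,3-dioxolan-4-yl]methanol | OC[C@@H]1OC(C)(C)O[C@H]1CO[Si](C)(C)C(C)(C)C | intermediate
3 | methyl (triphenylphosphoranylidene)acetate | COC(=O)C=P(c1ccccc1)(c1ccccc1)c1ccccc1 | starting material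
4 | (4R,5S)-5-(tert-butyldimethylsilyloxymethyl)-2,2-dimethyl-1,3-dioxolane-4-carbaldehyde (formed in the flask, not isolated) | O=C[C@@H]1OC(C)(C)O[C@H]1CO[Si](C)(C)C(C)(C)C | intermediate
5 | methyl (E)-3-[(4S,5S)-5-(tert-butyldimethylsilyloxymethyl)-2,2-dimethyl-1,3-dioxolan-4-yl]prop-2-enoate | COC(=O)/C=C/[C@@H]1OC(C)(C)O[C@H]1CO[Si](C)(C)C(C)(C)C | intermediate
6 | vinylmagnesium bromide | C=C[Mg]Br | starting material
7 | N,N-dimethylmethyleneiminium iodide (Eschenmoser's salt) | C=[N+](C)C.[I-] | starting material
8 | trimethylsilyl ketene acetal of the C7-vinyl ester, vinyl anti to O6 (formed in the flask, not isolated) | COC(O[Si](C)(C)C)=C[C@H](C=C)[C@@H]1OC(C)(C)O[C@H]1CO[Si](C)(C)C(C)(C)C | intermediate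
9 | methyl (3S)-2-[(dimethylamino)methyl]-3-[(4S,5S)-5-(tert-butyldimethylsilyloxymethyl)-2,2-dimethyl-1,3-dioxolan-4-yl]pent-4-enoate, C11 (ester α-carbon) epimers | COC(=O)C(CN(C)C)[C@H](C=C)[C@@H]1OC(C)(C)O[C@H]1CO[Si](C)(C)C(C)(C)C | intermediate
10 | methyl (3S)-2-[(dimethylamino)methyl]-3-[(4S,5S)-5-(hydroxymethyl)-2,2-dimethyl-1,3-dioxolan-4-yl]pent-4-enoate, C11 epimers | COC(=O)C(CN(C)C)[C@H](C=C)[C@@H]1OC(C)(C)O[C@H]1CO | intermediate
11 | methyl (3S)-2-[(dimethylamino)methyl]-3-[(4S,5R)-5-formyl-2,2-dimethyl-1,3-dioxolan-4-yl]pent-4-enoate, C11 epimers | COC(=O)C(CN(C)C)[C@H](C=C)[C@@H]1OC(C)(C)O[C@H]1C=O | intermediate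
12 | dimethyl (1-diazo-2-oxopropyl)phosphonate (Ohira–Bestmann reagent) | CC(=O)C(=[N+]=[N-])P(=O)(OC)OC | starting material
13 | methyl (3S)-2-[(dimethylamino)methyl]-3-[(4S,5S)-5-ethynyl-2,2-dimethyl-1,3-dioxolan-4-yl]pent-4-enoate, C11 epimers | COC(=O)C(CN(C)C)[C@H](C=C)[C@@H]1OC(C)(C)O[C@H]1C#C | intermediate
14 | (4S,5S)-3-[(dimethylamino)methyl]-4-ethenyl-5-[(1S)-1-hydroxyprop-2-yn-1-yl]oxolan-2-one, trans at C4/C5 of the lactone, C3 (C11) epimers | CN(C)CC1C(=O)O[C@H]([C@@H](O)C#C)[C@H]1C=C | intermediate
15 | (4S,5S)-3-[(dimethylamino)methyl]-4-ethenyl-5-[(1S)-1-(triethylsilyloxy)prop-2-yn-1-yl]oxolan-2-one, C11 epimers | CN(C)CC1C(=O)O[C@H]([C@@H](O[Si](CC)(CC)CC)C#C)[C@H]1C=C | intermediate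
16 | (2S,3S)-4-[(dimethylamino)methyl]-5-oxo-2-[(1S)-1-(triethylsilyloxy)prop-2-yn-1-yl]oxolane-3-carbaldehyde, C11 epimers | CN(C)CC1C(=O)O[C@H]([C@@H](O[Si](CC)(CC)CC)C#C)[C@H]1C=O | intermediate
17 | methyl 2-(bromomethyl)acrylate | C=C(CBr)C(=O)OC | starting material
18 | C8 trimethylsilyl ether of 19 (formed in the flask, not isolated) | CN(C)CC1C(=O)O[C@H]([C@@H](O[Si](CC)(CC)CC)C#C)[C@H]1[C@H](O[Si](C)(C)C)CC(=C)C(=O)OC | intermediate
19 | methyl (4R)-4-hydroxy-2-methylidene-4-{(2S,3R)-4-[(dimethylamino)methyl]-5-oxo-2-[(1S)-1-(triethylsilyloxy)prop-2-yn-1-yl]oxolan-3-yl}butanoate, C11 epimers | CN(C)CC1C(=O)O[C@H]([C@@H](O[Si](CC)(CC)CC)C#C)[C@H]1[C@H](O)CC(=C)C(=O)OC | intermediate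
20 | angelic acid, (Z)-2-methylbut-2-enoic acid | C/C=C(/C)C(=O)O | starting material
21 | methyl (4R)-4-{[(2Z)-2-methylbut-2-enoyl]oxy}-2-methylidene-4-{(2S,3R)-4-[(dimethylamino)methyl]-5-oxo-2-[(1S)-1-(triethylsilyloxy)prop-2-yn-1-yl]oxolan-3-yl}butanoate, C11 epimers | CN(C)CC1C(=O)O[C@H]([C@@H](O[Si](CC)(CC)CC)C#C)[C@H]1[C@H](OC(=O)/C(C)=C\C)CC(=C)C(=O)OC | intermediate
22 | trimethylsilyl ketene acetal of 23 at C10/C14 (formed in the flask, not isolated) | CN(C)CC1C(=O)O[C@H]([C@@H](O[Si](CC)(CC)CC)C#C)[C@H]1[C@H](OC(=O)/C(C)=C\C)CC(CC=C)=C(OC)O[Si](C)(C)C | intermediate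
23 | methyl (4R)-4-{[(2Z)-2-methylbut-2-enoyl]oxy}-2-(prop-2-en-1-yl)-4-{(2S,3R)-4-[(dimethylamino)methyl]-5-oxo-2-[(1S)-1-(triethylsilyloxy)prop-2-yn-1-yl]oxolan-3-yl}butanoate, C10 and C11 epimers | CN(C)CC1C(=O)O[C@H]([C@@H](O[Si](CC)(CC)CC)C#C)[C@H]1[C@H](OC(=O)/C(C)=C\C)CC(CC=C)C(=O)OC | intermediate
24 | N-methyl quaternary ammonium iodide of 23 (formed in the flask, not isolated) | C[N+](C)(C)CC1C(=O)O[C@H]([C@@H](O[Si](CC)(CC)CC)C#C)[C@H]1[C@H](OC(=O)/C(C)=C\C)CC(CC=C)C(=O)OC.[I-] | intermediate
25 | methyl (4R)-4-{[(2Z)-2-methylbut-2-enoyl]oxy}-4-{(2S,3R)-4-methylidene-5-oxo-2-[(1S)-1-(triethylsilyloxy)prop-2-yn-1-yl]oxolan-3-yl}-2-(prop-2-en-1-yl)butanoate, C10 epimers (key-step precursor) | C=C1C(=O)O[C@H]([C@@H](O[Si](CC)(CC)CC)C#C)[C@H]1[C@H](OC(=O)/C(C)=C\C)CC(CC=C)C(=O)OC | intermediate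
26 | ring A/ring B bicycle: ten-membered carbocycle trans-fused to the α-methylene lactone at C6–C7, (5S,6S,7R,8R), C5–OTES, C8 angelate, C10 bearing H and CO2Me (epimers), E-C1=C2, exocyclic C4=C15 (key-step product) | C=C1C(=O)O[C@H]2[C@H]1[C@H](OC(=O)/C(C)=C\C)CC(C(=O)OC)/C=C/CC(=C)[C@@H]2O[Si](CC)(CC)CC | intermediate
27 | TES ether of the target: as 26 but with the ring-cis C1=C10 alkene (E by CIP) conjugated to the C14 methyl ester, (5S,6S,7R,8R) | C=C1C(=O)O[C@H]2[C@H]1[C@H](OC(=O)/C(C)=C\C)C/C(C(=O)OC)=C\CCC(=C)[C@@H]2O[Si](CC)(CC)CC | intermediate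
28 | CNP0163095.1: (5S,6S,7R,8R)-5-hydroxy-8-angeloyloxy 6,12-lactone with C11=C13 and C4=C15 methylenes and the ring-cis C1=C10 methyl ester | C=C1C(=O)O[C@H]2[C@H]1[C@H](OC(=O)/C(C)=C\C)C/C(C(=O)OC)=C\CCC(=C)[C@@H]2O | target

Total step count: 16. Longest linear sequence: 16 steps (1 to 28).

Steps most likely to fail

Step 14 (Proposed new method). The strain of a ten-membered transition state may slow ring closure so that oligomerisation, catalyst trapping by chelation of the alkyne with the nearby lactone methylene, or bond formation at C15 takes over. The fallback uses known chemistry and moves the ring closure to C1=C10 by ring-closing metathesis. It leaves the route at 21. MeI gives the trimethylammonium iodide F1, and aqueous NaHCO3 eliminates it to the methylene lactone acrylate F2, as in step 13. The known intermolecular ruthenium-catalysed addition of allyl alcohol to a terminal alkyne ([CpRu(MeCN)3]PF6, acetone) then gives the γ,δ-unsaturated aldehyde F3, in which C4=C15, C3, C2 and C1 (as CHO) are in place. Takai methylenation (CH2I2, Zn, Ti(OiPr)4) converts the aldehyde into the terminal alkene of the triene F4. Ring-closing metathesis with the second-generation Grubbs catalyst at high dilution, between that vinyl group and the acrylate methylene, should form the ring-cis C1=C10 enoate directly and return to the route at 27, so step 15 is not needed. Closure onto the lactone methylene is not expected, because it would give a bridgehead alkene.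

Step 10. Facial control at C8 may be eroded by the α-stereocentre or by the pendant amine binding chromium, and the new alkoxide may lactonise onto the acrylate ester or the β-acyloxy aldehyde may eliminate under Lewis-acidic conditions. The fallback corrects the centre by inversion. From 16, an indium-mediated Barbier reaction with 17 (In powder, THF/aq. NH4Cl, rt) is not expected to be selective and gives 19 together with the C8-epimeric alcohol F5. After chromatographic separation 19 continues through step 11. F5 is esterified with angelic acid 20 under Mitsunobu conditions (PPh3, DIAD, toluene), which inverts C8 and rejoins the route at 21.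

Step 15. Conjugate addition of DBU to the lactone methylene, migration of that methylene into ring B, or Z to E isomerisation of the angelate may compete with the slow deprotonation at C10. The fallback protects the methylene, isomerises, then unmasks. From 26, dimethylamine in THF adds selectively to the lactone methylene and gives the dimethylamine adduct F6. DBU in toluene at 40 °C then conjugates the ester to the conjugated amine adduct F7. MeI gives the trimethylammonium iodide F8, and aqueous NaHCO3 regenerates the methylene lactone and returns to the route at 27.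

Further compounds

F1 | step 14 | N-methyl quaternary ammonium iodide of 21 | C[N+](C)(C)CC1C(=O)O[C@H]([C@@H](O[Si](CC)(CC)CC)C#C)[C@H]1[C@H](OC(=O)/C(C)=C\C)CC(=C)C(=O)OC.[I-]
F2 | step 14 | methylene lactone acrylate: 21 with C11=C13 in place of the aminomethyl group | C=C1C(=O)O[C@H]([C@@H](O[Si](CC)(CC)CC)C#C)[C@H]1[C@H](OC(=O)/C(C)=C\C)CC(=C)C(=O)OC
F3 | step 14 | γ,δ-unsaturated aldehyde: F2 with the alkyne replaced by C4(=C15H2)–C3H2–C2H2–C1HO | C=C1C(=O)O[C@H]([C@@H](O[Si](CC)(CC)CC)C(=C)CCC=O)[C@H]1[C@H](OC(=O)/C(C)=C\C)CC(=C)C(=O)OC
F4 | step 14 | triene: F3 with the aldehyde converted into a terminal vinyl group | C=C1C(=O)O[C@H]([C@@H](O[Si](CC)(CC)CC)C(=C)CCC=C)[C@H]1[C@H](OC(=O)/C(C)=C\C)CC(=C)C(=O)OC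
F5 | step 10 | C8 epimer of 19, (8S)-alcohol | CN(C)CC1C(=O)O[C@H]([C@@H](O[Si](CC)(CC)CC)C#C)[C@H]1[C@@H](O)CC(=C)C(=O)OC
F6 | step 15 | dimethylamine adduct of 26 at the lactone methylene | CN(C)CC1C(=O)O[C@H]2[C@H]1[C@H](OC(=O)/C(C)=C\C)CC(C(=O)OC)/C=C/CC(=C)[C@@H]2O[Si](CC)(CC)CC
F7 | step 15 | dimethylamine adduct of 27 | CN(C)CC1C(=O)O[C@H]2[C@H]1[C@H](OC(=O)/C(C)=C\C)C/C(C(=O)OC)=C\CCC(=C)[C@@H]2O[Si](CC)(CC)CC
F8 | step 15 | N-methyl quaternary ammonium iodide of F7 | C[N+](C)(C)CC1C(=O)O[C@H]2[C@H]1[C@H](OC(=O)/C(C)=C\C)C/C(C(=O)OC)=C\CCC(=C)[C@@H]2O[Si](CC)(CC)CC.[I-]
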